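## Retrosynthetic overview

- The target is the (2S)-flavanone; its C4 ketone is carried through the ring-forming step as a C4 methoxy group, so the late stage is only OMe → OH exchange, oxidation and MOM removal from the cis-4-methoxyflavan 17.
- The strategy rests on ring C being the O1–C2–C3–C4 chain hung on ring A. Cutting O1–C2 and C3–C4 gives a ring A heterodiene O1=C8a–C4a=C4 (a C4-methoxy ortho-quinone methide, made in the flask from salicylaldehyde 8 and trimethyl orthoformate 14) and the C2=C3 alkene of the 2,4-dioxygenated styrene 13.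
- Salicylaldehyde 8 comes from resorcinol: bis-MOM ether, directed lithiation/prenylation at C2, C–H borylation/oxidation to a symmetric phenol, ortho-formylation (regiochemistry forced by symmetry).
- Styrene 13 comes from 4,6-dibromoresorcinol: bis-MOM ether, mono Br/Li exchange with prenylation, Suzuki–Miyaura vinylation.
- Ring order: rings A and B are bought as arenes; ring C is the only ring formed (step 8), together with both stereocentres.

Key step: step 8

Assumption: the sense of induction of the chiral acid in step 8 cannot be predicted with confidence; the enantiomer of the catalyst is chosen so that (2S,4S)-17 is formed.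

Abbreviations: MOM = methoxymethyl; prenyl = 3-methylbut-2-en-1-yl.

## Route

Step 1
Reactants: 1 resorcinol
Product: 2 1,3-bis(methoxymethoxy)benzene
Conditions: NaH (2.4 equiv), MOMCl (2.4 equiv), DMF, 0 °C → rt
Reagents that add atoms: chloromethyl methyl ether (MOMCl), COCCl
Why: Williamson-type O-alkylation of the disodium resorcinolate with the hard electrophile MOMCl should give the bis-acetal, whose MOM groups later direct the lithiation and are removable by acid.

Step 2
Reactants: 2 1,3-bis(methoxymethoxy)benzene; 3 prenyl bromide (1-bromo-3-methylbut-2-ene)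
Product: 5 1,3-bis(methoxymethoxy)-2-(3-methylbut-2-en-1-yl)benzene, via 2,6-bis(methoxymethoxy)phenyllithium 4 (not isolated)
Conditions: n-BuLi (1.1 equiv), THF, 0 °C → rt; CuI (10 mol %), then 3 (1.2 equiv), −78 °C → rt
Reagents that add atoms: none
Why: Directed ortho-metalation takes place at C2 between the two chelating MOM ethers, and copper-catalysed allylic substitution on prenyl bromide occurs at the unhindered primary carbon (SN2) to give the linear prenyl arene.

Step 3
Reactants: 5 1,3-bis(methoxymethoxy)-2-(3-methylbut-2-en-1-yl)benzene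
Product: 7 3,5-bis(methoxymethoxy)-4-(3-methylbut-2-en-1-yl)phenol, via arylboronic acid pinacol ester 6 (not isolated)
Conditions: [Ir(OMe)(cod)]2 (1.5 mol %), 4,4'-di-tert-butyl-2,2'-bipyridine (3 mol %), B2pin2 (1.0 equiv), THF, 70 °C; then aq NaOH, 30% H2O2, 0 °C → rt
Reagents that add atoms: hydrogen peroxide, OO
Why: Sterically governed Hartwig–Miyaura C–H borylation of the 1,2,3-trisubstituted arene can only occur at C5, the single C–H bond without an ortho substituent, and basic peroxide oxidation of the C–B bond (1,2-aryl shift to oxygen) should give the symmetric phenol without touching the trisubstituted alkene or the MOM ethers.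

Step 4
Reactants: 7 3,5-bis(methoxymethoxy)-4-(3-methylbut-2-en-1-yl)phenol
Product: 8 6-hydroxy-2,4-bis(methoxymethoxy)-3-(3-methylbut-2-en-1-yl)benzaldehyde (the same compound as 2-hydroxy-4,6-bis(methoxymethoxy)-5-prenylbenzaldehyde)
Conditions: MgCl2 (3 equiv), Et3N (4 equiv), (CH2O)n (6 equiv), MeCN, 80 °C
Reagents that add atoms: formaldehyde (as paraformaldehyde), C=O
Why: Casnati–Skattebøl ortho-formylation through the magnesium phenoxide delivers formaldehyde only ortho to the free hydroxyl, and since the para position carries the prenyl group and the two ortho positions are equivalent by symmetry only one salicylaldehyde can form.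

Step 5
Reactants: 9 4,6-dibromoresorcinol
Product: 10 1,5-dibromo-2,4-bis(methoxymethoxy)benzene
Conditions: NaH (2.4 equiv), MOMCl (2.4 equiv), DMF, 0 °C → rt
Reagents that add atoms: chloromethyl methyl ether (MOMCl), COCCl
Why: Williamson-type O-alkylation of the acidic dibromoresorcinol as in step 1 should give the bis-MOM ether that stabilises the aryllithium of the next step.

Step 6
Reactants: 10 1,5-dibromo-2,4-bis(methoxymethoxy)benzene; 3 prenyl bromide
Product: 12 1-bromo-2,4-bis(methoxymethoxy)-5-(3-methylbut-2-en-1-yl)benzene, via 5-bromo-2,4-bis(methoxymethoxy)phenyllithium 11 (not isolated)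
Conditions: n-BuLi (1.0 equiv), THF, −78 °C; CuI (10 mol %), then 3 (1.3 equiv), −78 → 0 °C
Reagents that add atoms: none
Why: Bromine–lithium exchange with one equivalent of n-BuLi at −78 °C stops at the monolithio species, which is stabilised by the ortho MOM ether, and copper-catalysed SN2 allylation with prenyl bromide installs the linear prenyl group while the second bromide is kept for the vinylation.

Step 7
Reactants: 12 1-bromo-2,4-bis(methoxymethoxy)-5-(3-methylbut-2-en-1-yl)benzene
Product: 13 1-ethenyl-2,4-bis(methoxymethoxy)-5-(3-methylbut-2-en-1-yl)benzene (2,4-bis(methoxymethoxy)-5-prenylstyrene)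
Conditions: vinylboronic acid pinacol ester (1.5 equiv), PdCl2(dppf) (5 mol %), K2CO3 (3 equiv), 1,4-dioxane/H2O (5:1), 85 °C
Reagents that add atoms: vinylboronic acid pinacol ester, C=CB1OC(C)(C)C(C)(C)O1
Why: Suzuki–Miyaura coupling of the aryl bromide with the vinylboronate (oxidative addition to zerovalent palladium, transmetalation, reductive elimination) should give the styrene directly, the trisubstituted prenyl alkene being inert to Heck-type insertion.

Step 8
Reactants: 8 6-hydroxy-2,4-bis(methoxymethoxy)-3-(3-methylbut-2-en-1-yl)benzaldehyde; 13 2,4-bis(methoxymethoxy)-5-prenylstyrene; 14 trimethyl orthoformate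
Product: 17 (2S,4S)-4-methoxy-5,7-bis(methoxymethoxy)-2-[2,4-bis(methoxymethoxy)-5-(3-methylbut-2-en-1-yl)phenyl]-6-(3-methylbut-2-en-1-yl)chromane (2,4-cis), via dimethyl acetal 15 (not isolated), via methoxy ortho-quinone methide 16 (not isolated)
Conditions: 8 (1.0 equiv), 13 (1.5 equiv), 14 (2.0 equiv), 3,3'-bis(2,4,6-triisopropylphenyl)-1,1'-binaphthyl-2,2'-diyl hydrogen phosphate (10 mol %; the enantiomer that delivers (2S,4S)-17), 5 Å molecular sieves, toluene, −20 °C; Et3N quench
Reagents that add atoms: none
Why: Proposed new method: the phosphoric acid first catalyses acetalisation of 8 by 14 to 15 and then ionises this highly activated benzylic acetal to the methoxy-substituted ortho-quinone methide 16 (an oxocarbenium ion held as a hydrogen-bonded ion pair with the chiral phosphate), whose C4 is attacked by the terminal CH2 of the electron-rich styrene 13 (C3–C4 bond) before the ring A oxygen captures the 2',4'-dioxygenated benzylic cation at C2 (O1–C2 bond). The closest known reactions are the achiral acid-promoted salicylaldehyde/orthoformate/styrene annulation to 4-alkoxyflavans and chiral phosphoric acid-catalysed [4+2] cycloadditions of ortho-quinone methides with styrenes. Ring C closes as a six-membered oxacycle in an asynchronous inverse-electron-demand hetero-Diels–Alder mode, the heterodiene being O1=C8a–C4a=C4 and the dienophile the styrene C2=C3. C4 is set by the chiral phosphate, which shields one face of the (E)-configured heterodiene, and C2 follows from endo approach of the aryl group, which places aryl and methoxy on the same face and gives the 2,4-cis (2S,4S) product. The step needs enantiofacial control (catalyst), cis diastereoselectivity (endo closure) and regiocontrol, the last secured by the polarisation of the styrene, whose β-carbon is the nucleophile and whose α-carbon carries the cation that O1 traps. The weak acid, low temperature and basic quench are chosen so that MOM ethers, prenyl groups and the ionisable C2–O1 bond should survive, the trioxygenated ring A making a stronger acid unnecessary for ionisation.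

Step 9
Reactants: 17 (2S,4S)-4-methoxyflavan
Product: 18 (2S)-5,7-bis(methoxymethoxy)-2-[2,4-bis(methoxymethoxy)-5-(3-methylbut-2-en-1-yl)phenyl]-6-(3-methylbut-2-en-1-yl)chroman-4-ol (mixture of C4 epimers)
Conditions: PPTS (0.3 equiv), THF/H2O (4:1), 40 °C
Reagents that add atoms: water, O
Why: SN1 solvolysis, in which the C4 methoxy group, benzylic to the 5,7-dioxygenated ring A, ionises under acid too mild to cleave MOM ethers and the cation is captured by the large excess of water; C4 is scrambled without consequence because it is oxidised next, and C2 is not involved.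

Step 10
Reactants: 18 (2S)-flavan-4-ol (C4 epimers)
Product: 19 (2S)-5,7-bis(methoxymethoxy)-2-[2,4-bis(methoxymethoxy)-5-(3-methylbut-2-en-1-yl)phenyl]-6-(3-methylbut-2-en-1-yl)chroman-4-one
Conditions: Dess–Martin periodinane (1.5 equiv), pyridine (3 equiv), CH2Cl2, 0 °C → rt
Reagents that add atoms: none
Why: Dess–Martin oxidation of the secondary benzylic alcohol under buffered conditions should convert both C4 epimers into the flavanone without the base or strong acid that could open ring C, so the C2 configuration is kept.

Step 11
Reactants: 19 (2S)-tetra-O-MOM flavanone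
Product: 20 (2S)-2-[2,4-dihydroxy-5-(3-methylbut-2-en-1-yl)phenyl]-5,7-dihydroxy-6-(3-methylbut-2-en-1-yl)chroman-4-one (target)
Conditions: HCl (1.25 M in MeOH), rt → 40 °C
Reagents that add atoms: none
Why: Acid-catalysed acetal exchange with methanol removes the four MOM groups as dimethoxymethane, the 5-O-MOM group going first through hydrogen bonding to the C4 carbonyl, under conditions of the kind commonly used to unmask prenylated polyphenolic flavanones and mild enough that ring C should stay closed.

## Compound list

1 | resorcinol | Oc1cccc(O)c1 | starting material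
2 | 1,3-bis(methoxymethoxy)benzene | COCOc1cccc(OCOC)c1 | intermediate
3 | prenyl bromide (1-bromo-3-methylbut-2-ene) | CC(C)=CCBr | starting material
4 | 2,6-bis(methoxymethoxy)phenyllithium | [Li]c1c(OCOC)cccc1OCOC | intermediate (not isolated)
5 | 1,3-bis(methoxymethoxy)-2-(3-methylbut-2-en-1-yl)benzene | COCOc1cccc(OCOC)c1CC=C(C)C | intermediate
6 | 2-[3,5-bis(methoxymethoxy)-4-(3-methylbut-2-en-1-yl)phenyl]-4,4,5,5-tetramethyl-1,3,2-dioxaborolane | COCOc1cc(B2OC(C)(C)C(C)(C)O2)cc(OCOC)c1CC=C(C)C | intermediate (not isolated)
7 | 3,5-bis(methoxymethoxy)-4-(3-methylbut-2-en-1-yl)phenol | COCOc1cc(O)cc(OCOC)c1CC=C(C)C | intermediate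
8 | 6-hydroxy-2,4-bis(methoxymethoxy)-3-(3-methylbut-2-en-1-yl)benzaldehyde | O=Cc1c(O)cc(OCOC)c(CC=C(C)C)c1OCOC | intermediate
9 | 4,6-dibromoresorcinol | Oc1cc(O)c(Br)cc1Br | starting material
10 | 1,5-dibromo-2,4-bis(methoxymethoxy)benzene | COCOc1cc(OCOC)c(Br)cc1Br | intermediate
11 | 5-bromo-2,4-bis(methoxymethoxy)phenyllithium | [Li]c1cc(Br)c(OCOC)cc1OCOC | intermediate (not isolated)
12 | 1-bromo-2,4-bis(methoxymethoxy)-5-(3-methylbut-2-en-1-yl)benzene | CC(C)=CCc1cc(Br)c(OCOC)cc1OCOC | intermediate
13 | 1-ethenyl-2,4-bis(methoxymethoxy)-5-(3-methylbut-2-en-1-yl)benzene | C=Cc1cc(CC=C(C)C)c(OCOC)cc1OCOC | intermediate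
14 | trimethyl orthoformate | COC(OC)OC | starting material
15 | 2-(dimethoxymethyl)-3,5-bis(methoxymethoxy)-4-(3-methylbut-2-en-1-yl)phenol | COC(OC)c1c(O)cc(OCOC)c(CC=C(C)C)c1OCOC | intermediate (not isolated)
16 | (6E)-6-(methoxymethylidene)-3,5-bis(methoxymethoxy)-4-(3-methylbut-2-en-1-yl)cyclohexa-2,4-dien-1-one | CO/C=C1/C(=O)C=C(OCOC)C(CC=C(C)C)=C1OCOC | intermediate (not isolated)
17 | (2S,4S)-4-methoxy-5,7-bis(methoxymethoxy)-2-[2,4-bis(methoxymethoxy)-5-(3-methylbut-2-en-1-yl)phenyl]-6-(3-methylbut-2-en-1-yl)chromane | CC(C)=CCc1cc([C@@H]2C[C@H](OC)c3c(cc(OCOC)c(CC=C(C)C)c3OCOC)O2)c(OCOC)cc1OCOC | intermediate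
18 | (2S)-5,7-bis(methoxymethoxy)-2-[2,4-bis(methoxymethoxy)-5-(3-methylbut-2-en-1-yl)phenyl]-6-(3-methylbut-2-en-1-yl)chroman-4-ol, C4 epimers | CC(C)=CCc1cc([C@@H]2CC(O)c3c(cc(OCOC)c(CC=C(C)C)c3OCOC)O2)c(OCOC)cc1OCOC | intermediate
19 | (2S)-5,7-bis(methoxymethoxy)-2-[2,4-bis(methoxymethoxy)-5-(3-methylbut-2-en-1-yl)phenyl]-6-(3-methylbut-2-en-1-yl)chroman-4-one | CC(C)=CCc1cc([C@@H]2CC(=O)c3c(cc(OCOC)c(CC=C(C)C)c3OCOC)O2)c(OCOC)cc1OCOC | intermediate
20 | (2S)-2-[2,4-dihydroxy-5-(3-methylbut-2-en-1-yl)phenyl]-5,7-dihydroxy-6-(3-methylbut-2-en-1-yl)chroman-4-one | CC(C)=CCc1cc([C@@H]2CC(=O)c3c(cc(O)c(CC=C(C)C)c3O)O2)c(O)cc1O | target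

## Step count

Total: 11 steps. Longest linear sequence: 8 steps (steps 1–4, then 8–11, from resorcinol); the ring B branch is 3 steps (steps 5–7).

## Steps most likely to fail

**Step 8 (proposed new method).** Several processes may defeat it:
- Ionisation to 16 may be too slow with the weak acid, so that acid-induced oligomerisation of the styrene takes over.
- The ion pair may give poor enantiofacial selectivity.
- Any exo closure sets C2 opposite and shows up as lost enantiopurity once C4 is oxidised.
- Reversible C2–O1 ionisation of the product may erode the C2 configuration.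

Fallback, using only established reactions: it sets out from 8, 13 and 14 and rejoins the route at 19.
- Sc(OTf)3 (5 mol %) in CH2Cl2 at 0 °C should promote the same three-component annulation without asymmetric induction and give the racemic cis-4-methoxyflavan F1.
- PPTS in wet THF should then give the racemic flavan-4-ol F2, and Dess–Martin periodinane the racemic tetra-MOM flavanone F3.
- Kinetic resolution by Noyori-type asymmetric transfer hydrogenation (Cp*RhCl[(R,R)-TsDPEN] or its antipode, whichever consumes the (2R)-ketone; HCO2H/Et3N, EtOAc, rt, run to just past half conversion) should reduce the (2R)-enantiomer to the (2R,4R)-cis-flavan-4-ol F4.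
- F4 is separated by chromatography, leaving the (2S)-ketone, which is compound 19.

**Step 9.** The C4 cation may lose a C3 proton instead of adding water (E1 elimination to the flav-3-ene), or acid exposure long enough for exchange may begin to ionise C2–O1. Fallback: it sets out from 17 and rejoins at 19, skipping 18. The benzylic methyl ether is cleaved oxidatively with DDQ (1.2 equiv) in CH2Cl2/pH 7 buffer at 0 °C. Hydride abstraction from C4 gives the methoxy-oxocarbenium ion, water adds and methanol is lost, giving the ketone directly. This is the mode of action known from DDQ cleavage of p-methoxybenzyl-type ethers. No new compound is made (F0).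

**Step 11.** Protic acid may cyclise the prenyl groups onto the freed ortho phenols (chroman formation), add HCl or methanol across the alkenes, or racemise C2 by opening ring C to the chalcone. Fallback: it sets out from 19 and rejoins at 20. TMSOTf (8 equiv)/2,2'-bipyridyl (12 equiv) in CH2Cl2 at 0 °C converts aryl MOM ethers into aryl trimethylsilyl ethers without free protic acid and should give the tetrakis(trimethylsilyl) ether F5. Stirring F5 with neutral aqueous methanol should hydrolyse the silyl ethers to 20.

## Further compounds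

F1 | step 8 | racemic cis-4-methoxy-5,7-bis(methoxymethoxy)-2-[2,4-bis(methoxymethoxy)-5-prenylphenyl]-6-prenylchromane (both enantiomers shown) | CC(C)=CCc1cc([C@@H]2C[C@H](OC)c3c(cc(OCOC)c(CC=C(C)C)c3OCOC)O2)c(OCOC)cc1OCOC.CC(C)=CCc1cc([C@H]2C[C@@H](OC)c3c(cc(OCOC)c(CC=C(C)C)c3OCOC)O2)c(OCOC)cc1OCOC
F2 | step 8 | racemic 5,7-bis(methoxymethoxy)-2-[2,4-bis(methoxymethoxy)-5-prenylphenyl]-6-prenylchroman-4-ol (C4 epimers) | CC(C)=CCc1cc(C2CC(O)c3c(cc(OCOC)c(CC=C(C)C)c3OCOC)O2)c(OCOC)cc1OCOC
F3 | step 8 | racemic 5,7-bis(methoxymethoxy)-2-[2,4-bis(methoxymethoxy)-5-prenylphenyl]-6-prenylchroman-4-one | CC(C)=CCc1cc(C2CC(=O)c3c(cc(OCOC)c(CC=C(C)C)c3OCOC)O2)c(OCOC)cc1OCOC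
F4 | step 8 | (2R,4R)-5,7-bis(methoxymethoxy)-2-[2,4-bis(methoxymethoxy)-5-prenylphenyl]-6-prenylchroman-4-ol | CC(C)=CCc1cc([C@H]2C[C@@H](O)c3c(cc(OCOC)c(CC=C(C)C)c3OCOC)O2)c(OCOC)cc1OCOC
F0 | step 9 | none | none
F5 | step 11 | (2S)-5,7-bis(trimethylsilyloxy)-2-[2,4-bis(trimethylsilyloxy)-5-prenylphenyl]-6-prenylchroman-4-one | CC(C)=CCc1cc([C@@H]2CC(=O)c3c(cc(O[Si](C)(C)C)c(CC=C(C)C)c3O[Si](C)(C)C)O2)c(O[Si](C)(C)C)cc1O[Si](C)(C)C
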